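Time first: set the half-lives of these steps against the 5.0 d of the run.

all flasks: Sub2 0.690 M; Spx 0.690 M
- Monday's: Sub 0.69 M; Rea 0.897 M; time 5.0 d; a closed flask charged with all of it at once and left for 5.0 d
- Sunday's: Sub 0.69 M; Rea 0.897 M; a single well-mixed tank run continuously and read at steady state, 5.0 d in it on average
- Friday's: Sub 0.69 M (fed, over 2.50 d); Rea 0.897 M; time 5.0 d; all but Sub at the start; Sub goes in evenly over 2.50 d, the run ends at 5.0 d
- Saturday's: Sub 0.69 M; Rea 0.897 M (fed, over 2.50 d); time 5.0 d; a stirred flask in which Rea is dosed at a steady rate over 2.50 d without added volume, worked up at 5.0 d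

    Sub + Rea → Tgt (k1 = 1.2 × 10⁻⁴ L mol⁻¹ s⁻¹)
    Sub2 + Rea → Ofp (k2 = 2.2 × 10⁻⁴ L mol⁻¹ s⁻¹)
    Sub2 + Spx → Ofp2 (k3 = 5.7 × 10⁻⁶ L mol⁻¹ s⁻¹)
    Rea + Tgt → Ofp3 (k4 = 4.2 × 10⁻⁵ L mol⁻¹ s⁻¹)

- the stated concentrations are those of everything mixed, before any reaction; amounts are the same in each set-up
- the feed brings no volume worth counting
- run time (Monday's): 5.0 d

- order of the set-ups by the share of Tgt in all that became Tgt or Ofp3, at the outlet or at the end, highest first (Monday's / Sunday's / Friday's / Saturday's)
- share of Tgt in all that became Tgt or Ofp3, at the outlet or at the end, Monday's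
- share of Tgt in all that became Tgt or Ofp3, at the outlet or at the end, Sunday's
- share of Tgt in all that became Tgt or Ofp3, at the outlet or at the end, Friday's
- share of Tgt in all that became Tgt or Ofp3, at the outlet or at the end, Saturday's

**Ladder of times.** At the charged amounts, Sub2 halves by Rea in 0.0407 d, Sub by Rea in 0.075 d, Tgt by Rea in 0.21 d and Sub2 by Spx in 2.0 d, which is still shorter than the run. But Rea is the limiting reagent: its 0.897 M stands against 1.38 M of Sub and Sub2 together. So in Monday's I expect a quick scramble for Rea, then a slow tail of Spx on leftover Sub2, which touches neither Sub nor Tgt.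

**Spoiling ratio.** Making and spoiling Tgt both carry Rea, so Rea cancels from their ratio. What remains is the constant of spoiling over the constant of making, r = 0.350, a selectivity factor, multiplied by Tgt over Sub. Control changes hands when Tgt over Sub reaches 2.86. With Sub all in from the start and s the fraction left, the share is (s^r − s)/((1 − r)(1 − s)). In a steady tank it is 1/(1 + r(1 − s)/s).

**My reckoning.** Try s = 0.5 in Monday's. While Rea lasts, Sub2 falls close to s to the power 1.83, because Spx takes it far more slowly, so with the Rea lost to Tgt the flask uses 0.884 M of Rea, close to its charge. The share is then 87.6 %. The tank rule at that trial s gives 74.1 % for Sunday's, though the tank's own s is still to be seen. Saturday's obeys the same closed rule, and Spx has time on Sub2 during the 2.50 d dose, which leaves more Rea for Sub and Tgt, so I place it below Monday's. Friday's late Sub lies outside the rule, so my reckoning stops there.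

**Forecast.** The forecast gives Monday's > Saturday's > Friday's > Sunday's, with 87 % for Monday's, 68.5 % for Sunday's, 79.5 % for Friday's and 82.5 % for Saturday's, holding that “the back-mixed tank exposes Tgt to Rea at outlet conditions and does worst”.

**Result.** The simulation gives Monday's > Saturday's > Friday's > Sunday's: Monday's 87.0 %, Sunday's 68.5 %, Friday's 79.1 %, Saturday's 83.0 %. The rule with Monday's 48 % of Sub left gives 86.8 %, with Saturday's 38.9 % it gives 83.0 %, and the tank rule with Sunday's 43.3 % gives 68.6 %. Monday's has come to rest for the share: Rea is at 0 % by 2.50 d, and at 50.0 d the share is still 87.0 %. Ten times the time still moves Sub2 from 6.21 % to 0 % of its charge, and Spx from 78.0 % to 71.8 %.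

**Second flask.** With 0.41 M of Sub2 and Monday's other charges, 33.3 % of Sub is left, and the same ratio gives 80.2 %. The computed share there is 80.1 %, with Tgt at 53.5 % and Ofp3 at 13.2 %.

The constants used here were chosen freely; no experiment stands behind them.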